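**Retrosynthetic overview**
1. Target 19 ⇐ keto lactone 13: the C9 carbinol comes from the ketone, the angelate from esterification, and the C6–OH plus the 2-substituted acrolein from opening a 6,15-cyclic acetal.
2. γ-Lactone ⇐ 5-oxo acid 11 by enolate iodination and internal carboxylate SN2 (C8–O cis to C7–C11); the acid comes from the carvone isopropenyl group.
3. Key step: trans-4-hydroxycarvone 3 + alkenyl Grignard + chloroacetaldehyde give, in one flask, the oxirane and a fused tetrahydrofuran acetal (C5, C10 and C1 set together).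
4. 3 ⇐ (R)-carvone 1 by vinylogous Rubottom oxidation (C6–O); C7 is taken from carvone.
5. Ring order: cyclohexane bought with carvone; oxirane and temporary acetal ring together (step 2); lactone (step 5); acetal ring opened (step 6).

Atom labels are those of the target: ring C5–C10, C14 methyl on C10, oxirane C1–C2, C4(=C3)–C15 on C5, C11(=C13)–C12 on C7. "Top face" is the face of the C10 methyl.
Assumption: the acetal carbon C15 in 9–13 (and in F1–F3, F7) forms as a mixture of epimers; it is left undefined in the SMILES and is destroyed in step 6.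

**Step 1**
Reactants: 1 (R)-(−)-carvone
Product: 3 (4S,5R)-4-hydroxy-2-methyl-5-(prop-1-en-2-yl)cyclohex-2-en-1-one (trans-4-hydroxycarvone), via silyl dienol ether 2 (not isolated)
Conditions: KOC(CH3)3, THF, −78 to −40 °C; Me3SiCl; then mCPBA, NaHCO3, CH2Cl2, −40 °C; aq. citric acid
Reagents that add atoms: mCPBA (3-chloroperoxybenzoic acid), OOC(=O)c1cccc(Cl)c1
Why: Vinylogous Rubottom oxidation: reversible deprotonation gives the through-conjugated γ-dienolate, its O-silyl dienol ether is epoxidised at the remote, less hindered C5=C6 bond anti to the adjacent isopropenyl group, and collapse of the silyloxy epoxide gives the trans γ-hydroxy enone, which sets C6.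

**Step 2**
Reactants: 3 trans-4-hydroxycarvone; 4 2-bromo-3,3-diethoxyprop-1-ene; 5 chloroacetaldehyde (anhydrous)
Product: 9 tricyclic ketone 2-ethoxy-4-methyl-3-methylidene-4-[(2S)-oxiran-2-yl]-7-(prop-1-en-2-yl)hexahydro-1-benzofuran-5(2H)-one (tetrahydrofuran cis-fused at C5/C6 on the top face; isopropenyl below; oxiranyl below), via magnesium enolate 6 (not isolated), via chlorohydrin 7 (not isolated), via epoxy alcohol 8 (not isolated)
Conditions: 4 (2.2 equiv), Mg, THF, 40 °C; add 3, −78 to −20 °C; 5, −78 °C; NaOEt, EtOH, 0 °C; AcOH, 23 °C (one flask)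
Reagents that add atoms: none
Why: Proposed new method: the magnesium alkoxide of 3 binds a second equivalent of the alkenyl Grignard reagent and delivers it to C5 on the alkoxide face (also anti to the C7 isopropenyl), the tetrasubstituted magnesium enolate adds to chloroacetaldehyde anti to the new C5 group through a closed chair transition state with CH2Cl equatorial (giving S at C1 and the quaternary C10), ethoxide closes the chlorohydrin to the oxirane and acetic acid closes the cis γ-hydroxy acetal to the five-membered cyclic acetal, which protects C6–OH and the latent aldehyde; the closest known reactions are alkoxide-directed conjugate addition of Grignard reagents to 4-hydroxy enones, enolate-trapping aldol reactions and Darzens/Cornforth-type halohydrin closure.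

**Step 3**
Reactants: 9 tricyclic ketone
Product: 10 allylic alcohol (C12 hydroxymethyl; the C7 side chain is now 3-hydroxyprop-1-en-2-yl)
Conditions: SeO2 (cat.), t-BuOOH, CH2Cl2, 23 °C
Reagents that add atoms: tert-butyl hydroperoxide, CC(C)(C)OO
Why: Sharpless-type catalytic SeO2 allylic oxidation (ene reaction then [2,3]-shift) attacks the electron-rich isopropenyl methyl rather than the acetal-deactivated methylidene and, at 23 °C, leaves the ketone α-CH2 alone; no stereocentre is formed.

**Step 4**
Reactants: 10 allylic alcohol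
Product: 11 5-oxo acid (C12 carboxylic acid; the C7 side chain is now 1-carboxyvinyl)
Conditions: 2,2,6,6-tetramethylpiperidine-1-oxyl (cat.), NaOCl (cat.), NaClO2, MeCN, NaH2PO4/Na2HPO4 buffer pH 6.7, 35 °C
Reagents that add atoms: sodium chlorite, [Na+].[O-]Cl=O
Why: Oxoammonium/chlorite oxidation takes the primary allylic alcohol through the aldehyde to the acrylic acid at near-neutral pH, which the acid-labile cyclic acetal and the oxirane tolerate.

**Step 5**
Reactants: 11 5-oxo acid
Product: 13 keto lactone (8,12-olide cis-fused at C7/C8; C9 ketone; 6,15-cyclic ethyl acetal; oxirane), via iodo ketone 12 (not isolated)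
Conditions: LiN(SiMe3)2 (2.2 equiv), THF, −78 °C; I2, −78 to 0 °C
Reagents that add atoms: none
Why: Proposed new method: the ketone can enolise only towards C8 (C10 is quaternary), iodine adds to the carboxylate–enolate dianion anti to the C7 side chain and the carboxylate displaces iodide from the rear (5-exo-tet SN2), so C8–O ends cis to C7–C11, lithium iodide epimerising any wrongly placed iodide; the closest known reactions are α-iodination of lithium enolates and iodane-mediated lactonisation of 5-oxo carboxylic acids.

**Step 6**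
Reactants: 13 keto lactone
Product: 14 hydroxy enal (free C6–OH; C5 bears 3-oxoprop-1-en-2-yl; C9 ketone; lactone; oxirane)
Conditions: pyridinium p-toluenesulfonate (cat.), acetone/H2O, 23 °C
Reagents that add atoms: water, O
Why: Acid hydrolysis of the allylic cyclic acetal (allyl-stabilised oxocarbenium ion) is much faster than opening of the neopentyl-type oxirane and releases the C6 hydroxyl and the conjugated acrolein, which stays open-chain because lactol formation would cost the conjugation.

**Step 7**
Reactants: 14 hydroxy enal; 15 angelic acid ((Z)-2-methylbut-2-enoic acid)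
Product: 17 C6 angelate (C9 ketone; enal; lactone; oxirane), via mixed anhydride 16 (not isolated)
Conditions: 15, 2,4,6-trichlorobenzoyl chloride, Et3N, toluene, 23 °C; then 14, 4-(dimethylamino)pyridine, 23 °C
Reagents that add atoms: none
Why: Yamaguchi esterification through the mixed anhydride acylates the only free hydroxyl (C6) at 23 °C, mild enough to keep the (Z)-geometry of the angelate.

**Step 8**
Reactants: 17 C6 angelate
Product: 18 diol (C9–OH cis to the lactone oxygen; C15 primary allylic alcohol)
Conditions: NaBH4, CeCl3·7H2O, MeOH, −78 to −40 °C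
Reagents that add atoms: none
Why: Luche reduction gives 1,2-reduction only: hydride adds to the C9 ketone anti to the C8–O bond (polar Felkin–Anh) from the convex face of the cis-fused lactone, which sets C9–OH cis to C8–O, while the enal goes to the allylic alcohol and the two conjugated esters are untouched.

**Step 9**
Reactants: 18 diol
Product: 19 target CNP0113462.5
Conditions: MnO2, CH2Cl2, 23 °C
Reagents that add atoms: none
Why: MnO2 oxidises only the primary allylic alcohol back to the enal; the saturated secondary C9 alcohol does not react.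

**Compound list**
1 | (R)-(−)-carvone | CC1=CC[C@H](CC1=O)C(C)=C | starting material
2 | (5S)-2-methyl-5-(prop-1-en-2-yl)-1-(trimethylsilyloxy)cyclohexa-1,3-diene | C[Si](C)(C)OC1=C(C)C=C[C@@H](C(C)=C)C1 | intermediate (not isolated)
3 | (4S,5R)-4-hydroxy-2-methyl-5-(prop-1-en-2-yl)cyclohex-2-en-1-one | O=C1C[C@H](C(C)=C)[C@@H](O)C=C1C | intermediate
4 | 2-bromo-3,3-diethoxyprop-1-ene | CCOC(OCC)C(Br)=C | starting material
5 | chloroacetaldehyde | ClCC=O | starting material
6 | bis(bromomagnesium) enolate–alkoxide of the C5 adduct | CCOC(OCC)C(=C)[C@@H]1[C@H](O[Mg]Br)[C@@H](C(C)=C)CC(O[Mg]Br)=C1C | intermediate (not isolated)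
7 | chlorohydrin aldol (C10 bears (1S)-2-chloro-1-hydroxyethyl; C6–OH free; diethyl acetal) | O=C1C[C@H](C(C)=C)[C@@H](O)[C@@H](C(=C)C(OCC)OCC)[C@]1(C)[C@H](O)CCl | intermediate (not isolated)
8 | epoxy alcohol (oxirane closed; C6–OH free; diethyl acetal) | O=C1C[C@H](C(C)=C)[C@@H](O)[C@@H](C(=C)C(OCC)OCC)[C@]1(C)[C@H]2CO2 | intermediate (not isolated)
9 | 2-ethoxy-4-methyl-3-methylidene-4-[(2S)-oxiran-2-yl]-7-(prop-1-en-2-yl)hexahydro-1-benzofuran-5(2H)-one | O=C1C[C@H](C(C)=C)[C@H]2OC(OCC)C(=C)[C@H]2[C@]1(C)[C@H]3CO3 | intermediate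
10 | allylic alcohol (7-(3-hydroxyprop-1-en-2-yl) analogue of 9) | O=C1C[C@H](C(CO)=C)[C@H]2OC(OCC)C(=C)[C@H]2[C@]1(C)[C@H]3CO3 | intermediate
11 | 5-oxo acid (7-(1-carboxyvinyl) analogue of 9) | O=C1C[C@H](C(C(=O)O)=C)[C@H]2OC(OCC)C(=C)[C@H]2[C@]1(C)[C@H]3CO3 | intermediate
12 | α-iodo ketone of 11 (iodine at C8 on the top face) | O=C1[C@@H](I)[C@H](C(C(=O)O)=C)[C@H]2OC(OCC)C(=C)[C@H]2[C@]1(C)[C@H]3CO3 | intermediate (not isolated)
13 | keto lactone (8,12-olide; C9 ketone; 6,15-cyclic ethyl acetal; oxirane) | C=C1C(=O)O[C@@H]2[C@H]1[C@H]3OC(OCC)C(=C)[C@H]3[C@](C)([C@H]4CO4)C2=O | intermediate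
14 | hydroxy enal (C6–OH; C15 aldehyde; C9 ketone; lactone; oxirane) | C=C1C(=O)O[C@@H]2[C@H]1[C@@H](O)[C@@H](C(=C)C=O)[C@](C)([C@H]3CO3)C2=O | intermediate
15 | angelic acid | C/C=C(/C)C(=O)O | starting material
16 | angelic 2,4,6-trichlorobenzoic anhydride | C/C=C(/C)C(=O)OC(=O)c1c(Cl)cc(Cl)cc1Cl | intermediate (not isolated)
17 | C6 angelate of 14 | C=C1C(=O)O[C@@H]2[C@H]1[C@@H](OC(=O)/C(C)=C\C)[C@@H](C(=C)C=O)[C@](C)([C@H]3CO3)C2=O | intermediate
18 | diol (C9–OH; C15–OH) | C=C1C(=O)O[C@@H]2[C@H]1[C@@H](OC(=O)/C(C)=C\C)[C@@H](C(=C)CO)[C@](C)([C@H]3CO3)[C@@H]2O | intermediate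
19 | CNP0113462.5 | C=C1C(=O)O[C@@H]2[C@H]1[C@@H](OC(=O)/C(C)=C\C)[C@@H](C(=C)C=O)[C@](C)([C@H]3CO3)[C@@H]2O | target

**Totals**
Total step count: 9. Longest linear sequence: 9 (1 → 19).

**Steps most likely to fail**

Step 2 (1,2-addition, retro-aldol before oxirane closure, or poor C1 selectivity). The fallback sets out from 3 and returns at 9, delivering the side chain through a tether instead of by direction. Ethoxyallene and N-bromosuccinimide convert 3 into the mixed bromoacetal F1. A nickel-catalysed reductive conjugate cyclisation (NiCl2·glyme, neocuproine, Mn powder, Et3SiCl) closes the acetal ring onto C5 and gives the regiodefined triethylsilyl enol ether F2. MeLi regenerates the enolate, which adds to 5 to give the cyclic-acetal chlorohydrin F3, and K2CO3 in EtOH closes the oxirane to 9.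

Step 1 (cross-conjugated instead of linear dienolate, or aromatisation to carvacrol). The fallback sets out from 1 and returns at 3 through an endoperoxide. NaBH4 with CeCl3·7H2O gives cis-carveol F4. 2,4-Dinitrobenzenesulfenyl chloride and Et3N effect 1,4-dehydration ([2,3]-shift, then sulfoxide elimination) to the diene F5. Singlet oxygen (tetraphenylporphyrin, light) adds anti to the isopropenyl group to give the endoperoxide F6, and Et3N (Kornblum–DeLaMare rearrangement, removal of the more accessible C9–H) gives 3.

Step 5 (elimination of HI to the enone, or poor iodination). The fallback sets out from 11 and returns at 13, replacing iodination by hydroxylation and inversion. Rubottom oxidation (Me3SiOTf, Et3N; dimethyldioxirane; mild acid) gives the α-hydroxy keto acid F7 with C8–OH on the top face. Intramolecular Mitsunobu lactonisation (PPh3, diisopropyl azodicarboxylate) then closes the lactone with inversion at C8 to 13.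

**Further compounds**
F1 | step 2 | mixed bromoacetal of 3 (C6–O–CH(OEt)–C(Br)=CH2) | O=C1C[C@H](C(C)=C)[C@@H](OC(OCC)C(Br)=C)C=C1C
F2 | step 2 | triethylsilyl enol ether of the cyclised acetal ketone | CC[Si](CC)(CC)OC1=C(C)[C@@H]2C(=C)C(OCC)O[C@@H]2[C@@H](C(C)=C)C1
F3 | step 2 | cyclic-acetal chlorohydrin | O=C1C[C@H](C(C)=C)[C@H]2OC(OCC)C(=C)[C@H]2[C@]1(C)[C@H](O)CCl
F4 | step 1 | cis-carveol | O[C@@H]1C[C@H](C(C)=C)CC=C1C
F5 | step 1 | (5S)-2-methyl-5-(prop-1-en-2-yl)cyclohexa-1,3-diene | CC1=CC[C@H](C(C)=C)C=C1
F6 | step 1 | 1,4-endoperoxide of F5 (peroxide bridge C6/C9 on the top face) | CC1=C[C@@H]2OO[C@H]1C[C@@H]2C(C)=C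
F7 | step 5 | α-hydroxy keto acid (C8–OH on the top face) | O=C1[C@@H](O)[C@H](C(C(=O)O)=C)[C@H]2OC(OCC)C(=C)[C@H]2[C@]1(C)[C@H]3CO3
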